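**Retrosynthetic overview**
- Target ⇒ phenol desilylation, Steglich aroylation of the hindered 6-OH and selective acetylation of the 9-OH (daucane numbering) ⇒ cis-6,9-diol of the trans-hydroazulene.
- cis-Diol ⇒ singlet-oxygen 1,4-dioxygenation of the 6,8-diene, both C–O bonds on the face away from the angular methyl.
- Diene ⇒ dienyl triflate ⇒ one-carbon ring expansion of a trans-hydrindenone by a β-oxido-carbenoid 1,2-alkenyl shift (1,1-dibromoethane); the six-membered ring becomes the seven-membered ring and C-8 with its methyl is inserted.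
- Hydrindenone ⇒ Saegusa oxidation ⇐ samarium Barbier closure of the cyclopentanol (sets C-4) ⇐ enantioselective Diels–Alder adduct of an (E)-β,β-disubstituted enone and a 2-silyloxybutadiene (sets C-1 and C-5, trans).
- Ring order: cyclohexene (Diels–Alder) → cyclopentane (Barbier) → six-to-seven ring expansion; pieces are 4-bromobut-1-yne, isobutyryl chloride, methyl vinyl ketone, 1,1-dibromoethane and TBS-protected 4-bromophenol.

The enantiomer of the oxazaborolidine·AlBr3 catalyst that directs the diene to the Cα-Re face of the (E)-enone dienophile is used in step 3.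

**Step 1**
Reactants: 1 4-bromobut-1-yne; 2 2-methylpropanoyl chloride
Product: 4 (E)-7-bromo-2,5-dimethylhept-4-en-3-one, via alkenylalane 3 (not isolated)
Conditions: AlMe3 (2.5 equiv), Cp2ZrCl2 (25 mol%), CH2Cl2, 0 °C to rt; evaporate excess AlMe3; then 2, Pd(PPh3)4 (5 mol%), THF, 0 °C to rt
Reagents that add atoms: trimethylaluminium, C[Al](C)C
Why: Negishi zirconium-catalysed carboalumination adds methyl and aluminium syn across the terminal alkyne (methyl to the internal carbon), and palladium-catalysed acylation of the alkenylalane with retention gives the (E)-enone with the acyl group cis to the new methyl.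

**Step 2**
Reactants: 5 but-3-en-2-one
Product: 6 tert-butyl(buta-1,3-dien-2-yloxy)dimethylsilane
Conditions: TBSOTf, Et3N, Et2O, 0 °C to rt
Reagents that add atoms: tert-butyldimethylsilyl trifluoromethanesulfonate, CC(C)(C)[Si](C)(C)OS(=O)(=O)C(F)(F)F
Why: Silyl enol ether formation by soft enolisation of the methyl ketone gives the cross-conjugated 2-silyloxydiene.

**Step 3**
Reactants: 4 (E)-7-bromo-2,5-dimethylhept-4-en-3-one; 6 tert-butyl(buta-1,3-dien-2-yloxy)dimethylsilane
Product: 7 1-[(1R,6S)-6-(2-bromoethyl)-4-[(tert-butyldimethylsilyl)oxy]-6-methylcyclohex-3-en-1-yl]-2-methylpropan-1-one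
Conditions: B-(o-tolyl)oxazaborolidine from α,α-diphenylprolinol (15 mol%, whichever enantiomer leads to (1R,6S)-7), AlBr3 (12 mol%), CH2Cl2, −40 °C, 24 h
Reagents that add atoms: none
Why: Proposed new method: enantioselective Diels–Alder reaction of a β,β-disubstituted acyclic enone with a 2-silyloxydiene under a cationic oxazaborolidine·AlBr3 Lewis acid — the catalyst binds the carbonyl of the s-cis enone on the lone pair anti to the isopropyl group (α-C–H···O contact) and screens one alkene face, the concerted asynchronous [4+2] joins the diene CH2 next to the silyloxy carbon to the β-carbon ("para" orientation) and transfers the (E)-geometry suprafacially, so the acyl group at C-1 is trans to the bromoethyl group on the new quaternary C-6; the closest known reactions are oxazaborolidinium-catalysed Diels–Alder additions of 2-silyloxydienes to less substituted enones and the achiral AlBr3/AlMe3-catalysed hindered Diels–Alder of silyloxydienes with β,β-disubstituted enones.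

**Step 4**
Reactants: 7 1-[(1R,6S)-6-(2-bromoethyl)-4-[(tert-butyldimethylsilyl)oxy]-6-methylcyclohex-3-en-1-yl]-2-methylpropan-1-one
Product: 8 (1R,3aR,7aR)-5-[(tert-butyldimethylsilyl)oxy]-1-isopropyl-3a-methyl-2,3,3a,4,7,7a-hexahydro-1H-inden-1-ol
Conditions: SmI2 (2.5 equiv), HMPA, THF, 0 °C to rt; aq. NaHCO3
Reagents that add atoms: none
Why: Samarium Barbier cyclisation (the primary bromide is reduced to an alkylsamarium that adds to the ketone to close the five-membered ring); the two side chains are trans, so a trans-hydrindane forms, and the isopropyl group takes the open face syn to H-7a and anti to the 3a-methyl, leaving the new hydroxyl cis to that methyl (1R).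

**Step 5**
Reactants: 8 (1R,3aR,7aR)-5-[(tert-butyldimethylsilyl)oxy]-1-isopropyl-3a-methyl-2,3,3a,4,7,7a-hexahydro-1H-inden-1-ol
Product: 9 (1R,3aR,7aR)-1-hydroxy-1-isopropyl-3a-methyl-1,2,3,3a,4,7a-hexahydro-5H-inden-5-one
Conditions: Pd(OAc)2 (1.1 equiv), MeCN, 40 °C
Reagents that add atoms: none
Why: Saegusa–Ito oxidation of the silyl enol ether; the enol ether double bond fixed by the cycloaddition lies on the only side of the carbonyl that has a β-hydrogen, so the 6,7-enone is the single regioisomer.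

**Step 6**
Reactants: 9 (1R,3aR,7aR)-1-hydroxy-1-isopropyl-3a-methyl-1,2,3,3a,4,7a-hexahydro-5H-inden-5-one; 10 1,1-dibromoethane
Product: 13 (1R,3aR,8aR)-1-hydroxy-1-isopropyl-3a,6-dimethyl-1,2,3,3a,4,8a-hexahydroazulen-5-yl trifluoromethanesulfonate, via dibromoethyl carbinolate 11 (not isolated), via lithium dienolate 12 (not isolated)
Conditions: 10 (1.3 equiv), lithium 2,2,6,6-tetramethylpiperidide (2.1 equiv), THF, −95 °C; n-BuLi (1.2 equiv), −95 to −30 °C; PhNTf2 (1.3 equiv), −78 to 0 °C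
Reagents that add atoms: N-phenylbis(trifluoromethanesulfonimide), O=S(=O)(N(c1ccccc1)S(=O)(=O)C(F)(F)F)C(F)(F)F
Why: Nozaki–Yamamoto β-oxido carbenoid ring expansion — 1,1-dibromoethyllithium adds 1,2 to the enone, bromine–lithium exchange gives a carbenoid whose carbon accepts a 1,2-shift of the alkenyl carbon (sp2 carbon migrates in preference to the neopentyl-type CH2) with loss of bromide, giving regiospecifically the seven-membered lithium dienolate that carries the new methyl-bearing carbon and is trapped on oxygen as the dienyl triflate (the hindered tertiary alkoxide is not triflated).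

**Step 7**
Reactants: 13 (1R,3aR,8aR)-1-hydroxy-1-isopropyl-3a,6-dimethyl-1,2,3,3a,4,8a-hexahydroazulen-5-yl trifluoromethanesulfonate
Product: 14 (1R,3aR,8aR)-1-isopropyl-3a,6-dimethyl-1,2,3,3a,4,8a-hexahydroazulen-1-ol
Conditions: Pd(OAc)2 (5 mol%), PPh3 (10 mol%), HCO2H, Et3N, DMF, 60 °C
Reagents that add atoms: none
Why: Palladium-catalysed formate hydrogenolysis of a vinyl triflate (Cacchi reduction) replaces the triflate by hydrogen and leaves the conjugated diene in place.

**Step 8**
Reactants: 14 (1R,3aR,8aR)-1-isopropyl-3a,6-dimethyl-1,2,3,3a,4,8a-hexahydroazulen-1-ol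
Product: 16 (1R,3aR,5S,8S,8aS)-1-isopropyl-3a,6-dimethyl-1,2,3,3a,4,5,8,8a-octahydroazulene-1,5,8-triol, via endoperoxide 15 (not isolated)
Conditions: O2, tetraphenylporphyrin (1 mol%), visible light, CH2Cl2, −30 °C; then thiourea, MeOH, rt
Reagents that add atoms: dioxygen, O=O
Why: Singlet-oxygen [4+2] cycloaddition to the cisoid cycloheptadiene takes place on the face of H-8a, away from the angular methyl and the C-1 quaternary carbon, and thiourea reduction of the O–O bond gives the cis-5,8-diol, so both new stereocentres are set together.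

**Step 9**
Reactants: 16 (1R,3aR,5S,8S,8aS)-1-isopropyl-3a,6-dimethyl-1,2,3,3a,4,5,8,8a-octahydroazulene-1,5,8-triol
Product: 17 (1R,3aR,5S,8S,8aS)-1,8-dihydroxy-1-isopropyl-3a,6-dimethyl-1,2,3,3a,4,5,8,8a-octahydroazulen-5-yl acetate
Conditions: Ac2O (1.05 equiv), pyridine, CH2Cl2, 0 °C
Reagents that add atoms: acetic anhydride, CC(=O)OC(C)=O
Why: Sterically controlled acetylation — the 5-OH is flanked by a CH2 and reacts, whereas the 8-OH next to the ring-fusion CH between two quaternary carbons and the tertiary 1-OH stay free.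

**Step 10**
Reactants: 18 (4-bromophenoxy)(tert-butyl)dimethylsilane
Product: 20 4-[(tert-butyldimethylsilyl)oxy]benzoic acid, via aryllithium 19 (not isolated)
Conditions: n-BuLi, THF, −78 °C; CO2; then cold 1 M HCl
Reagents that add atoms: carbon dioxide, O=C=O
Why: Bromine–lithium exchange and carboxylation of the aryllithium; the aryl silyl ether survives the brief cold acidic work-up.

**Step 11**
Reactants: 17 (1R,3aR,5S,8S,8aS)-1,8-dihydroxy-1-isopropyl-3a,6-dimethyl-1,2,3,3a,4,5,8,8a-octahydroazulen-5-yl acetate; 20 4-[(tert-butyldimethylsilyl)oxy]benzoic acid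
Product: 21 (3R,3aS,4S,7S,8aR)-7-acetoxy-3-hydroxy-3-isopropyl-6,8a-dimethyl-1,2,3,3a,4,7,8,8a-octahydroazulen-4-yl 4-[(tert-butyldimethylsilyl)oxy]benzoate
Conditions: DCC, DMAP, CH2Cl2, rt
Reagents that add atoms: none
Why: Steglich esterification acylates the remaining secondary allylic alcohol, the tertiary alcohol does not react and no stereocentre is touched.

**Step 12**
Reactants: 21 (3R,3aS,4S,7S,8aR)-7-acetoxy-3-hydroxy-3-isopropyl-6,8a-dimethyl-1,2,3,3a,4,7,8,8a-octahydroazulen-4-yl 4-[(tert-butyldimethylsilyl)oxy]benzoate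
Product: 22 (3R,3aS,4S,7S,8aR)-7-acetoxy-3-hydroxy-3-isopropyl-6,8a-dimethyl-1,2,3,3a,4,7,8,8a-octahydroazulen-4-yl 4-hydroxybenzoate
Conditions: TBAF, AcOH, THF, 0 °C
Reagents that add atoms: none
Why: Buffered fluoride desilylation cleaves the aryl silyl ether selectively, and the acetate and the benzoate are stable under these conditions.

**Compound list**
1 | 4-bromobut-1-yne | C#CCCBr | starting material
2 | 2-methylpropanoyl chloride (isobutyryl chloride) | CC(C)C(=O)Cl | starting material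
3 | (E)-(4-bromo-2-methylbut-1-en-1-yl)dimethylalane | C[Al](C)/C=C(\C)CCBr | intermediate (not isolated)
4 | (E)-7-bromo-2,5-dimethylhept-4-en-3-one | CC(C)C(=O)/C=C(\C)CCBr | intermediate
5 | but-3-en-2-one (methyl vinyl ketone) | CC(=O)C=C | starting material
6 | tert-butyl(buta-1,3-dien-2-yloxy)dimethylsilane | C=CC(=C)O[Si](C)(C)C(C)(C)C | intermediate
7 | 1-[(1R,6S)-6-(2-bromoethyl)-4-[(tert-butyldimethylsilyl)oxy]-6-methylcyclohex-3-en-1-yl]-2-methylpropan-1-one | CC(C)C(=O)[C@@H]1CC=C(O[Si](C)(C)C(C)(C)C)C[C@@]1(C)CCBr | intermediate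
8 | (1R,3aR,7aR)-5-[(tert-butyldimethylsilyl)oxy]-1-isopropyl-3a-methyl-2,3,3a,4,7,7a-hexahydro-1H-inden-1-ol (trans-fused, OH cis to the angular methyl) | C1=C(O[Si](C)(C)C(C)(C)C)C[C@@]2(C)CC[C@@](O)(C(C)C)[C@@H]2C1 | intermediate
9 | (1R,3aR,7aR)-1-hydroxy-1-isopropyl-3a-methyl-1,2,3,3a,4,7a-hexahydro-5H-inden-5-one | O=C1C[C@@]2(C)CC[C@@](O)(C(C)C)[C@@H]2C=C1 | intermediate
10 | 1,1-dibromoethane | CC(Br)Br | starting material
11 | dilithium (1R,3aR,7aR)-5-(1,1-dibromoethyl)-1-isopropyl-3a-methyl-2,3,3a,4,5,7a-hexahydro-1H-indene-1,5-bis(olate), both C-5 epimers | CC(Br)(Br)C1(O[Li])C[C@@]2(C)CC[C@@](O[Li])(C(C)C)[C@@H]2C=C1 | intermediate (not isolated)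
12 | dilithium (1R,3aR,8aR)-1-isopropyl-3a,6-dimethyl-1,2,3,3a,4,8a-hexahydroazulene-1,5-bis(olate) | CC1=C(O[Li])C[C@@]2(C)CC[C@@](O[Li])(C(C)C)[C@@H]2C=C1 | intermediate (not isolated)
13 | (1R,3aR,8aR)-1-hydroxy-1-isopropyl-3a,6-dimethyl-1,2,3,3a,4,8a-hexahydroazulen-5-yl trifluoromethanesulfonate | CC1=C(OS(=O)(=O)C(F)(F)F)C[C@@]2(C)CC[C@@](O)(C(C)C)[C@@H]2C=C1 | intermediate
14 | (1R,3aR,8aR)-1-isopropyl-3a,6-dimethyl-1,2,3,3a,4,8a-hexahydroazulen-1-ol | CC1=CC[C@@]2(C)CC[C@@](O)(C(C)C)[C@@H]2C=C1 | intermediate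
15 | (1R,3aR,5S,8S,8aS)-5,8-epidioxy-1-isopropyl-3a,6-dimethyl-1,2,3,3a,4,5,8,8a-octahydroazulen-1-ol | CC1=C[C@@H]2OO[C@H]1C[C@@]3(C)CC[C@@](O)(C(C)C)[C@@H]32 | intermediate (not isolated)
16 | (1R,3aR,5S,8S,8aS)-1-isopropyl-3a,6-dimethyl-1,2,3,3a,4,5,8,8a-octahydroazulene-1,5,8-triol | O[C@H]1C[C@@]2(C)CC[C@@](O)(C(C)C)[C@@H]2[C@@H](O)C=C1C | intermediate
17 | (1R,3aR,5S,8S,8aS)-1,8-dihydroxy-1-isopropyl-3a,6-dimethyl-1,2,3,3a,4,5,8,8a-octahydroazulen-5-yl acetate | CC(=O)O[C@H]1C[C@@]2(C)CC[C@@](O)(C(C)C)[C@@H]2[C@@H](O)C=C1C | intermediate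
18 | (4-bromophenoxy)(tert-butyl)dimethylsilane | CC(C)(C)[Si](C)(C)Oc1ccc(Br)cc1 | starting material
19 | {4-[(tert-butyldimethylsilyl)oxy]phenyl}lithium | [Li]c1ccc(O[Si](C)(C)C(C)(C)C)cc1 | intermediate (not isolated)
20 | 4-[(tert-butyldimethylsilyl)oxy]benzoic acid | CC(C)(C)[Si](C)(C)Oc1ccc(C(=O)O)cc1 | intermediate
21 | (3R,3aS,4S,7S,8aR)-7-acetoxy-3-hydroxy-3-isopropyl-6,8a-dimethyl-1,2,3,3a,4,7,8,8a-octahydroazulen-4-yl 4-[(tert-butyldimethylsilyl)oxy]benzoate | CC(=O)O[C@H]1C[C@@]2(C)CC[C@@](O)(C(C)C)[C@@H]2[C@@H](OC(=O)c2ccc(O[Si](C)(C)C(C)(C)C)cc2)C=C1C | intermediate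
22 | (3R,3aS,4S,7S,8aR)-7-acetoxy-3-hydroxy-3-isopropyl-6,8a-dimethyl-1,2,3,3a,4,7,8,8a-octahydroazulen-4-yl 4-hydroxybenzoate (CNP0305796.2) | CC(=O)O[C@H]1C[C@@]2(C)CC[C@@](O)(C(C)C)[C@@H]2[C@@H](OC(=O)c2ccc(O)cc2)C=C1C | target

**Step count and risks**
Total step count: 12. Longest linear sequence: 10 steps (steps 1, 3, 4, 5, 6, 7, 8, 9, 11, 12); steps 2 and 10 are side branches.

The three steps most likely to fail:

Step 3 (the new enantioselective Diels–Alder). The β,β-disubstituted enone is a poor dienophile, a stepwise Mukaiyama–Michael path could erode the trans relationship, and the enantioselectivity is untested. The fallback uses known chemistry and sets out from 4 and 6. The cycloaddition is run with the achiral mixed Lewis acid AlBr3/AlMe3 (the known hindered Diels–Alder of 2-silyloxydienes with β,β-disubstituted enones), which gives racemic 7, that is 7 together with 1-[(1S,6R)-6-(2-bromoethyl)-4-[(tert-butyldimethylsilyl)oxy]-6-methylcyclohex-3-en-1-yl]-2-methylpropan-1-one F1. Steps 4 and 5 are carried out on the racemate, so that (1S,3aS,7aS)-5-[(tert-butyldimethylsilyl)oxy]-1-isopropyl-3a-methyl-2,3,3a,4,7,7a-hexahydro-1H-inden-1-ol F2 and (1S,3aS,7aS)-1-hydroxy-1-isopropyl-3a-methyl-1,2,3,3a,4,7a-hexahydro-5H-inden-5-one F3 accompany 8 and 9. Racemic 9 is then resolved by preparative HPLC on an amylose carbamate chiral stationary phase, and the fallback comes back to the route at 9.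

Step 4 (Barbier closure). Simple reduction of the C–Br bond or of the hindered ketone may compete, and the facial outcome at C-1 rests on a steric argument. The fallback sets out from 7. Finkelstein exchange (NaI, acetone, reflux) gives 1-[(1R,6S)-4-[(tert-butyldimethylsilyl)oxy]-6-(2-iodoethyl)-6-methylcyclohex-3-en-1-yl]-2-methylpropan-1-one F4. Iodine–lithium exchange (t-BuLi, 2.1 equiv, Et2O/pentane, −78 °C) then generates a primary alkyllithium that closes onto the ketone. This is a polar, exchange-initiated carbanion cyclisation in which a compact lithium alkoxide replaces the bulky samarium alkoxide in the stereo-determining step. It comes back to the route at 8.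

Step 6 (carbenoid ring expansion). The amide base may enolise 9, the CH2 may migrate instead of the alkenyl carbon, and the carbenoid may decompose. The fallback sets out from 9. 1,2-Addition of 1-(phenylselanyl)ethyllithium (from 1,1-bis(phenylselanyl)ethane and n-BuLi, THF, −78 °C) gives (1R,3aR,7aR)-1-isopropyl-3a-methyl-5-[1-(phenylselanyl)ethyl]-2,3,3a,4,5,7a-hexahydro-1H-indene-1,5-diol F5 as a diastereomer mixture. Silver-promoted semipinacol ring enlargement (AgBF4 on Al2O3, CH2Cl2, rt; selenium leaves and the alkenyl carbon shifts) gives (1R,3aR,8aR)-1-hydroxy-1-isopropyl-3a,6-dimethyl-2,3,3a,4,6,8a-hexahydroazulen-5(1H)-one F6. Deprotonation at the doubly activated C-6 with KN(SiMe3)2 and O-triflation with PhNTf2 (THF, −78 °C) gives 13, where the fallback comes back to the route.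

**Further compounds**
F1 | step 3 | 1-[(1S,6R)-6-(2-bromoethyl)-4-[(tert-butyldimethylsilyl)oxy]-6-methylcyclohex-3-en-1-yl]-2-methylpropan-1-one (ent-7) | CC(C)C(=O)[C@H]1CC=C(O[Si](C)(C)C(C)(C)C)C[C@]1(C)CCBr
F2 | step 3 | (1S,3aS,7aS)-5-[(tert-butyldimethylsilyl)oxy]-1-isopropyl-3a-methyl-2,3,3a,4,7,7a-hexahydro-1H-inden-1-ol (ent-8) | C1=C(O[Si](C)(C)C(C)(C)C)C[C@]2(C)CC[C@](O)(C(C)C)[C@H]2C1
F3 | step 3 | (1S,3aS,7aS)-1-hydroxy-1-isopropyl-3a-methyl-1,2,3,3a,4,7a-hexahydro-5H-inden-5-one (ent-9) | O=C1C[C@]2(C)CC[C@](O)(C(C)C)[C@H]2C=C1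
F4 | step 4 | 1-[(1R,6S)-4-[(tert-butyldimethylsilyl)oxy]-6-(2-iodoethyl)-6-methylcyclohex-3-en-1-yl]-2-methylpropan-1-one | CC(C)C(=O)[C@@H]1CC=C(O[Si](C)(C)C(C)(C)C)C[C@@]1(C)CCI
F5 | step 6 | (1R,3aR,7aR)-1-isopropyl-3a-methyl-5-[1-(phenylselanyl)ethyl]-2,3,3a,4,5,7a-hexahydro-1H-indene-1,5-diol (diastereomer mixture at C-5 and the side-chain carbon) | CC([Se]c1ccccc1)C1(O)C[C@@]2(C)CC[C@@](O)(C(C)C)[C@@H]2C=C1
F6 | step 6 | (1R,3aR,8aR)-1-hydroxy-1-isopropyl-3a,6-dimethyl-2,3,3a,4,6,8a-hexahydroazulen-5(1H)-one (C-6 epimers) | CC1C(=O)C[C@@]2(C)CC[C@@](O)(C(C)C)[C@@H]2C=C1
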